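## Retrosynthetic overview

1. Target ⇒ Evans–Tishchenko reduction (sets C-1, leaves the acetate on O-3) ⇒ macrocyclic β-hydroxy enone.
2. Macrocycle ⇒ ring-closing direct aldol (C-2–C-3, new method; ten-membered ring formed last) ⇒ open keto-enal on a finished α-methylene-γ-lactone.
3. Keto-enal ⇒ Wittig (C-9=C-10, E), Mannich methylenation, Nozaki–Hiyama–Kishi coupling (C-5–C-6, Z-iodide) then lactonisation (five-membered lactone formed first).
4. Lactone precursor ⇒ diarylprolinol-catalysed anti cross-aldol (C-7–C-8) of methyl 4-oxobutanoate with 2,2-dimethoxyacetaldehyde; Z-iodide from propargyl alcohol.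
5. Ring order: γ-lactone (step 5), then ten-membered carbocycle (step 10).

Assumption: positions are given in germacrane numbering (lactone carbonyl C-12, exocyclic methylene C-13); prop-2-yn-1-ol, methyl 4-oxobutanoate, 2,2-dimethoxyacetaldehyde (60% aqueous) and 3-(triphenylphosphoranylidene)butan-2-one are taken as catalogue chemicals.

## Route

Step 1
Reactants: 1 prop-2-yn-1-ol
Product: 3 (Z)-3-iodo-2-methylprop-2-en-1-ol, via alkenylmagnesium chelate 2 (not isolated)
Conditions: MeMgBr (2.5 equiv), CuI (10 mol%), THF, −10 °C → rt; then I2, −40 → 0 °C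
Reagents that add atoms: methylmagnesium bromide (C[Mg]Br); iodine (II)
Why: Alkoxide-directed, copper-catalysed anti-carbomagnesiation of the propargylic alkoxide puts methyl on the internal carbon and magnesium cis to CH2O in a five-membered chelate, and iodinolysis with retention gives the Z-iodide (no stereocentre).

Step 2
Reactants: 3 (Z)-3-iodo-2-methylprop-2-en-1-ol
Product: 4 tert-butyl{[(Z)-3-iodo-2-methylprop-2-en-1-yl]oxy}dimethylsilane
Conditions: TBSCl, imidazole, CH2Cl2, 0 °C → rt
Reagents that add atoms: tert-butyldimethylsilyl chloride (CC(C)(C)[Si](C)(C)Cl)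
Why: Imidazole-assisted silylation masks the primary allylic hydroxyl for the enolate chemistry of step 6; alkene geometry is untouched.

Step 3
Reactants: 5 methyl 4-oxobutanoate; 6 2,2-dimethoxyacetaldehyde
Product: 7 methyl (3R,4S)-3-formyl-4-hydroxy-5,5-dimethoxypentanoate
Conditions: (R)-bis[3,5-bis(trifluoromethyl)phenyl](pyrrolidin-2-yl)methanol (10 mol%), 6 (60% in H2O, 2 equiv), DMF, 4 °C, slow addition of 5
Reagents that add atoms: none
Why: Enamine cross-aldol in which only 5 can form the enamine and the catalyst hydroxyl hydrogen-bonds the non-enolisable aldehyde 6 in a List–Houk-type transition state, giving the anti aldol and setting C-7 and C-8 (the first stereocentres) in the sense dictated by the (R)-catalyst.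

Step 4
Reactants: 7 methyl (3R,4S)-3-formyl-4-hydroxy-5,5-dimethoxypentanoate
Product: 8 methyl (3R,4S)-3-formyl-5,5-dimethoxy-4-(tigloyloxy)pentanoate
Conditions: tigloyl chloride (1.3 equiv), pyridine, 4-(dimethylamino)pyridine (5 mol%), CH2Cl2, −20 °C
Reagents that add atoms: (E)-2-methylbut-2-enoyl chloride (C/C=C(\C)C(Cl)=O)
Why: Nucleophile-catalysed O-acylation installs the C-8 tiglate directly at low temperature with a weak base, so that β-elimination and C-7 epimerisation of the aldehyde are avoided and no stereocentre is touched.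

Step 5
Reactants: 8 methyl (3R,4S)-3-formyl-5,5-dimethoxy-4-(tigloyloxy)pentanoate; 4 tert-butyl{[(Z)-3-iodo-2-methylprop-2-en-1-yl]oxy}dimethylsilane
Product: 10 tigloyloxy trans-γ-lactone dimethyl acetal silyl ether, via hydroxy ester 9 (not isolated)
Conditions: CrCl2 (6 equiv), NiCl2 (2 mol%), DMSO, rt; then pyridinium p-toluenesulfonate (cat.), PhMe, 50 °C
Reagents that add atoms: none
Why: Nozaki–Hiyama–Kishi alkenylation with retention of the Z-geometry, in which the alkenylchromium adds to the α-branched β-acyloxy aldehyde in the Felkin–Anh sense that here coincides with 1,3-anti induction and sets C-6 (R), after which the γ-hydroxy ester closes to the trans-lactone.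

Step 6
Reactants: 10 tigloyloxy trans-γ-lactone dimethyl acetal silyl ether
Product: 13 α-methylene lactone dimethyl acetal silyl ether, via Mannich base 11 (not isolated), via ammonium iodide 12 (not isolated)
Conditions: LiN(SiMe3)2 (1.1 equiv), THF, −78 °C; [CH2=NMe2]I, −78 → 0 °C; then MeI, CH2Cl2, rt; then NaHCO3 (aq)
Reagents that add atoms: N,N-dimethylmethaniminium iodide (C=[N+](C)C.[I-]); iodomethane (CI)
Why: Mannich reaction of the lactone lithium enolate with Eschenmoser's salt, then N-quaternisation and E1cB (Hofmann-type) elimination, in which the lactone α-CH2 is the only readily enolisable site (the tiglate has no α-hydrogen), the methyl brought in by iodomethane is carried only by 12 and departs as trimethylamine, and the transient C-11 centre disappears.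

Step 7
Reactants: 13 α-methylene lactone dimethyl acetal silyl ether
Product: 14 α-methylene lactone hydroxy aldehyde
Conditions: CF3CO2H/H2O (4:1), CH2Cl2, 0 °C → rt
Reagents that add atoms: water (O)
Why: Acid hydrolysis cleaves the dimethyl acetal and the primary silyl ether in one operation, while the esters, the lactone and the C-8 centre (not enolised under cold acid) are left alone.

Step 8
Reactants: 14 α-methylene lactone hydroxy aldehyde; 15 3-(triphenylphosphoranylidene)butan-2-one
Product: 16 hydroxy E-enone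
Conditions: 15 (1.5 equiv), CH2Cl2, 40 °C
Reagents that add atoms: none
Why: Wittig olefination with a stabilised α-branched keto ylide gives the E-trisubstituted enone (C-9=C-10) and brings in C-10, C-14, C-1 and C-2 without epimerising the α-acyloxy centre C-8.

Step 9
Reactants: 16 hydroxy E-enone
Product: 17 seco keto-enal
Conditions: MnO2 (20 equiv), CH2Cl2, rt
Reagents that add atoms: none
Why: Chemoselective allylic oxidation of the primary allylic alcohol under neutral heterogeneous conditions gives the Z-enal without Z/E isomerisation.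

Step 10
Reactants: 17 seco keto-enal
Product: 18 macrocyclic β-hydroxy enone
Conditions: (R,R)-2,6-bis{[2-(hydroxydiphenylmethyl)pyrrolidin-1-yl]methyl}-4-methylphenol (30 mol%), Et2Zn (60 mol%), 4 Å MS, THF (2 mM), −20 → 0 °C
Reagents that add atoms: none
Why: Proposed new method: a ring-closing version of the dinuclear-zinc direct aldol, in which one zinc alkoxide of the catalyst deprotonates only the enone methyl group (C-2) to a zinc enolate while the second zinc binds the Z-enal, so that both ends of 17 sit in one chiral pocket and the ten-membered ring closes at low temperature with catalyst-controlled attack on the aldehyde face that gives (3S); the closest known reaction is the intermolecular dinuclear-zinc direct aldol of methyl vinyl ketone and other methyl ketones with aldehydes.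

Step 11
Reactants: 18 macrocyclic β-hydroxy enone
Product: 19 target CNP0319825.6
Conditions: SmI2 (30 mol%), MeCHO (10 equiv), THF, −10 °C
Reagents that add atoms: acetaldehyde (CC=O)
Why: Evans–Tishchenko reduction, in which the samarium-bound hemiacetal of the C-3 hydroxyl with acetaldehyde delivers hydride intramolecularly to the C-1 ketone through a chair-like six-membered transition state, giving the 1,3-anti (1S) carbinol and leaving the acetate on O-3.

## Compound list

1 | prop-2-yn-1-ol | C#CCO | starting material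
2 | bromomagnesium (Z)-3-(bromomagnesio)-2-methylprop-2-en-1-olate | Br[Mg]/C=C(/C)CO[Mg]Br | intermediate
3 | (Z)-3-iodo-2-methylprop-2-en-1-ol | I/C=C(/C)CO | intermediate
4 | tert-butyl{[(Z)-3-iodo-2-methylprop-2-en-1-yl]oxy}dimethylsilane | I/C=C(/C)CO[Si](C)(C)C(C)(C)C | intermediate
5 | methyl 4-oxobutanoate | COC(=O)CCC=O | starting material
6 | 2,2-dimethoxyacetaldehyde | COC(OC)C=O | starting material
7 | methyl (3R,4S)-3-formyl-4-hydroxy-5,5-dimethoxypentanoate | O=C[C@H](CC(=O)OC)[C@H](O)C(OC)OC | intermediate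
8 | methyl (3R,4S)-3-formyl-5,5-dimethoxy-4-{[(E)-2-methylbut-2-enoyl]oxy}pentanoate | O=C[C@H](CC(=O)OC)[C@H](OC(=O)/C(C)=C/C)C(OC)OC | intermediate
9 | methyl (3S,4R,5Z)-7-{[tert-butyl(dimethyl)silyl]oxy}-3-[(1S)-2,2-dimethoxy-1-{[(E)-2-methylbut-2-enoyl]oxy}ethyl]-4-hydroxy-6-methylhept-5-enoate | COC(=O)C[C@H]([C@H](OC(=O)/C(C)=C/C)C(OC)OC)[C@H](O)/C=C(/C)CO[Si](C)(C)C(C)(C)C | intermediate
10 | (1S)-1-[(2R,3S)-2-[(Z)-3-{[tert-butyl(dimethyl)silyl]oxy}-2-methylprop-1-en-1-yl]-5-oxooxolan-3-yl]-2,2-dimethoxyethyl (E)-2-methylbut-2-enoate | O=C1C[C@H]([C@H](OC(=O)/C(C)=C/C)C(OC)OC)[C@@H](/C=C(/C)CO[Si](C)(C)C(C)(C)C)O1 | intermediate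
11 | compound 10 carrying CH2NMe2 on the lactone α-carbon (C-11), trans to the C-7 side chain | O=C1[C@@H](CN(C)C)[C@H]([C@H](OC(=O)/C(C)=C/C)C(OC)OC)[C@@H](/C=C(/C)CO[Si](C)(C)C(C)(C)C)O1 | intermediate
12 | N-methyl quaternary ammonium iodide of 11 | O=C1[C@@H](C[N+](C)(C)C)[C@H]([C@H](OC(=O)/C(C)=C/C)C(OC)OC)[C@@H](/C=C(/C)CO[Si](C)(C)C(C)(C)C)O1.[I-] | intermediate
13 | (1S)-1-[(2R,3S)-2-[(Z)-3-{[tert-butyl(dimethyl)silyl]oxy}-2-methylprop-1-en-1-yl]-4-methylidene-5-oxooxolan-3-yl]-2,2-dimethoxyethyl (E)-2-methylbut-2-enoate | O=C1C(=C)[C@H]([C@H](OC(=O)/C(C)=C/C)C(OC)OC)[C@@H](/C=C(/C)CO[Si](C)(C)C(C)(C)C)O1 | intermediate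
14 | (1S)-1-[(2R,3S)-2-[(Z)-3-hydroxy-2-methylprop-1-en-1-yl]-4-methylidene-5-oxooxolan-3-yl]-2-oxoethyl (E)-2-methylbut-2-enoate | O=C1C(=C)[C@H]([C@H](OC(=O)/C(C)=C/C)C=O)[C@@H](/C=C(/C)CO)O1 | intermediate
15 | 3-(triphenylphosphoranylidene)butan-2-one | CC(=O)C(C)=P(c1ccccc1)(c1ccccc1)c1ccccc1 | starting material
16 | (1R,2E)-1-[(2R,3S)-2-[(Z)-3-hydroxy-2-methylprop-1-en-1-yl]-4-methylidene-5-oxooxolan-3-yl]-3-methyl-4-oxopent-2-en-1-yl (E)-2-methylbut-2-enoate | O=C1C(=C)[C@H]([C@H](OC(=O)/C(C)=C/C)/C=C(\C)C(C)=O)[C@@H](/C=C(/C)CO)O1 | intermediate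
17 | (1R,2E)-3-methyl-1-[(2R,3S)-4-methylidene-2-[(Z)-2-methyl-3-oxoprop-1-en-1-yl]-5-oxooxolan-3-yl]-4-oxopent-2-en-1-yl (E)-2-methylbut-2-enoate | O=C1C(=C)[C@H]([C@H](OC(=O)/C(C)=C/C)/C=C(\C)C(C)=O)[C@@H](/C=C(/C)C=O)O1 | intermediate
18 | (3S,6R,7S,8R)-3-hydroxy-1-oxo-8-{[(E)-2-methylbut-2-enoyl]oxy}germacra-4Z,9E,11(13)-trien-12,6-olide | C=C1C(=O)O[C@@H]2/C=C(/C)[C@@H](O)CC(=O)/C(C)=C/[C@@H](OC(=O)/C(C)=C/C)[C@@H]12 | intermediate
19 | (1S,3S,6R,7S,8R)-3-acetoxy-1-hydroxy-8-{[(E)-2-methylbut-2-enoyl]oxy}germacra-4Z,9E,11(13)-trien-12,6-olide (CNP0319825.6) | C=C1C(=O)O[C@@H]2/C=C(/C)[C@@H](OC(C)=O)C[C@H](O)/C(C)=C/[C@@H](OC(=O)/C(C)=C/C)[C@@H]12 | target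

## Step count and risks

Total step count: 11. Longest linear sequence: 9 steps (steps 3–11; the branch through steps 1, 2 and 5–11 is equally long).

The three steps most likely to fail:

**Step 10 (the proposed new ring-closing aldol).** The ten-membered ring may not close in competition with oligomerisation, or the catalyst may not override the conformational bias at C-3. The fallback uses known chemistry, sets out from 16 and comes back at 18. Me3SiOTf/Et3N (CH2Cl2, −78 °C) silylates the ketone on its methyl side and the primary hydroxyl to give the bis(trimethylsilyl) dienol ether F1. NBS (THF, −78 °C) followed by a citric acid work-up gives the bromomethyl ketone F2, and MnO2 oxidises this to the bromo keto-enal F3. SmI2 (2.2 equiv, THF, −78 °C, 1 mM) then closes the ring by the known samarium Reformatsky-type aldol of an α-bromo ketone onto an aldehyde, giving 18; C-3 is then set by the samarium chelate, and any epimer is separated.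

**Step 5 (C-6 configuration in the Nozaki–Hiyama–Kishi coupling, on a β-acyloxy aldehyde that can eliminate).** The fallback replaces substrate-controlled addition by a hydroxyl-directed reduction; it sets out from 7 and 4 and comes back at 10. Coupling of the untigloylated aldol 7 with 4 (CrCl2, NiCl2, DMSO) gives the diol ester F4 as a C-6 epimer mixture. MnO2 oxidises only the allylic carbinol to the β-hydroxy enone F5. Me4NBH(OAc)3 (MeCN/AcOH, −30 °C, Evans–Saksena reduction) delivers hydride from the C-8 hydroxyl and gives the 1,3-anti diol F6. Pyridinium p-toluenesulfonate closes the favoured trans-lactone through O-6 to the hydroxy lactone F7, and tigloyl chloride/pyridine then gives 10. This detour also avoids acylating the β-hydroxy aldehyde in step 4.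

**Step 11 (Evans–Tishchenko reduction on a strained macrocycle that also holds reducible groups, with possible 1,3-acyl migration).** The fallback separates acylation from reduction; it sets out from 18 and comes back at 19. Ac2O/pyridine with 4-(dimethylamino)pyridine (0 °C) gives the β-acetoxy enone F8. Corey–Bakshi–Shibata reduction with (R)-1-methyl-3,3-diphenyltetrahydro-1H,3H-pyrrolo[1,2-c][1,3,2]oxazaborole (20 mol%) and catecholborane (toluene, −78 °C) then reduces the α-methyl enone 1,2 under catalyst control to the (1S)-carbinol 19.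

Further compounds

F1 | step 10 | bis(trimethylsilyl) dienol ether of 16 (2-silyloxydiene at C-1/C-2, trimethylsilyl ether at O-3) | O=C1C(=C)[C@H]([C@H](OC(=O)/C(C)=C/C)/C=C(\C)C(=C)O[Si](C)(C)C)[C@@H](/C=C(/C)CO[Si](C)(C)C)O1
F2 | step 10 | bromomethyl ketone of 16 (bromine on C-2, free C-3 hydroxyl) | O=C1C(=C)[C@H]([C@H](OC(=O)/C(C)=C/C)/C=C(\C)C(=O)CBr)[C@@H](/C=C(/C)CO)O1
F3 | step 10 | bromo keto-enal (C-2 bromide of 17) | O=C1C(=C)[C@H]([C@H](OC(=O)/C(C)=C/C)/C=C(\C)C(=O)CBr)[C@@H](/C=C(/C)C=O)O1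
F4 | step 5 | methyl (3S,5Z)-7-{[tert-butyl(dimethyl)silyl]oxy}-4-hydroxy-3-[(1S)-1-hydroxy-2,2-dimethoxyethyl]-6-methylhept-5-enoate, C-4 epimer mixture | COC(=O)C[C@H]([C@H](O)C(OC)OC)C(O)/C=C(/C)CO[Si](C)(C)C(C)(C)C
F5 | step 5 | methyl (3R,5Z)-7-{[tert-butyl(dimethyl)silyl]oxy}-3-[(1S)-1-hydroxy-2,2-dimethoxyethyl]-6-methyl-4-oxohept-5-enoate | COC(=O)C[C@H]([C@H](O)C(OC)OC)C(=O)/C=C(/C)CO[Si](C)(C)C(C)(C)C
F6 | step 5 | methyl (3S,4R,5Z)-7-{[tert-butyl(dimethyl)silyl]oxy}-4-hydroxy-3-[(1S)-1-hydroxy-2,2-dimethoxyethyl]-6-methylhept-5-enoate | COC(=O)C[C@H]([C@H](O)C(OC)OC)[C@H](O)/C=C(/C)CO[Si](C)(C)C(C)(C)C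
F7 | step 5 | (4R,5R)-5-[(Z)-3-{[tert-butyl(dimethyl)silyl]oxy}-2-methylprop-1-en-1-yl]-4-[(1S)-1-hydroxy-2,2-dimethoxyethyl]oxolan-2-one | O=C1C[C@H]([C@H](O)C(OC)OC)[C@@H](/C=C(/C)CO[Si](C)(C)C(C)(C)C)O1
F8 | step 11 | (3S,6R,7S,8R)-3-acetoxy-1-oxo-8-{[(E)-2-methylbut-2-enoyl]oxy}germacra-4Z,9E,11(13)-trien-12,6-olide | C=C1C(=O)O[C@@H]2/C=C(/C)[C@@H](OC(C)=O)CC(=O)/C(C)=C/[C@@H](OC(=O)/C(C)=C/C)[C@@H]12
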